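**Plan**
- Retrosynthesis cuts, in order: the two aryl O–Me bonds; the CH2–CH2 bond between the ring-bound CH2 and the chain (sulfone alkylation, C10 ring piece + C18 aryl-geranyl piece); then the two ring bonds flanking the tetrasubstituted C=C.
- Enabling feature: in the cyclohexene ring the tetrasubstituted C=C (methyl-bearing carbon and chain-bearing carbon) lies between a ring CH2 and the quaternary CMe2 carbon. With a temporary C=C between the two remaining ring CH2 carbons, the ring is the cyclohexa-1,4-diene adduct of 4-methylpenta-1,3-diene and a 2-butynyl unit.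
- Helper groups: the first side-chain carbon is carried as a formyl group, which activates and orients the alkyne and is then reduced to the CH2 handle; the extra ring C=C is hydrogenated.
- Forward order: the ring is made first (step 1) and trimmed to β-cyclogeranyl phenyl sulfone (steps 2–4); the aryl-geranyl bromide is made separately (steps 5–7); the two are joined (step 8), desulfonylated (step 9) and demethylated (step 10).
- Stereochemistry: the target has no stereocentre. One E-alkene comes from geranyl bromide; the other from E-selective allylic oxidation of the terminal E-methyl group. Neither is touched afterwards.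

Key step: step 1

Remark: but-2-ynal is taken as a purchasable reagent; compound 15 forms as a racemate at the sulfone carbon, which becomes CH2 in step 9.

**Step 1**
Reactants: 1 but-2-ynal; 2 4-methylpenta-1,3-diene
Product: 3 2,6,6-trimethylcyclohexa-1,4-diene-1-carbaldehyde
Conditions: 2 (3 equiv), BHT (cat.), toluene, sealed tube, 120–130 °C
Reagents that add atoms: none
Why: Thermal normal-demand Diels–Alder reaction: the s-cis conformer of 2 and ynal 1 combine in one concerted, asynchronous, suprafacial [4π+2π] cycloaddition, the known reaction type in which a conjugated alkynyl carbonyl compound and a 1,3-diene give a cyclohexa-1,4-diene. The six-membered carbocycle closes in this single cycloaddition, which forms the CH2–C(Me)= bond and the CMe2–C(CHO)= bond together and leaves the former alkyne as the tetrasubstituted ring C=C. No stereocentre arises. The selectivity needed is regiochemical (CMe2 beside the formyl-bearing carbon): the formyl group puts the largest LUMO coefficient on the methyl-bearing alkyne carbon, and the two methyl groups of 2 put the largest HOMO coefficient on its CH2 terminus and stabilise positive charge at the CMe2 end of the asynchronous transition state. A linear alkyne dienophile avoids the inward methyl group of 2, which is why an ynal under simple forcing conditions is chosen for this hindered diene; the quaternary carbon of 3 rules out aromatisation.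

**Step 2**
Reactants: 3 2,6,6-trimethylcyclohexa-1,4-diene-1-carbaldehyde
Product: 4 (2,6,6-trimethylcyclohexa-1,4-dien-1-yl)methanol
Conditions: NaBH4, CeCl3·7H2O, MeOH, 0 °C
Reagents that add atoms: none
Why: Luche 1,2-reduction of the hindered enal; the near-neutral, cold conditions should keep the skipped diene from moving into conjugation.

**Step 3**
Reactants: 4 (2,6,6-trimethylcyclohexa-1,4-dien-1-yl)methanol
Product: 5 β-cyclogeraniol [(2,6,6-trimethylcyclohex-1-en-1-yl)methanol]
Conditions: H2 (1 atm), RhCl(PPh3)3 (5 mol %), benzene–EtOH, rt
Reagents that add atoms: none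
Why: Homogeneous hydrogenation with RhCl(PPh3)3 discriminates by alkene substitution: the cis-disubstituted ring alkene should be reduced while the tetrasubstituted one is inert, and no double-bond migration or allylic C–O hydrogenolysis is expected.

**Step 4**
Reactants: 5 β-cyclogeraniol
Product: 7 β-cyclogeranyl phenyl sulfone [(2,6,6-trimethylcyclohex-1-en-1-yl)methyl phenyl sulfone], via β-cyclogeranyl bromide 6 (not isolated)
Conditions: PBr3, pyridine (cat.), Et2O, −10 °C; then PhSO2Na, DMF, rt
Reagents that add atoms: sodium benzenesulfinate, [Na+].[O-]S(=O)c1ccccc1; phosphorus tribromide, BrP(Br)Br (its bromine stays only in 6)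
Why: Bromination of the primary allylic alcohol, then SN2 S-alkylation of the sulfinate in a dipolar aprotic solvent; the labile bromide is used crude.

**Step 5**
Reactants: 8 1,4-dimethoxybenzene; 9 geranyl bromide [(2E)-1-bromo-3,7-dimethylocta-2,6-diene]
Product: 11 2-geranyl-1,4-dimethoxybenzene, via 2,5-dimethoxyphenyllithium 10 (not isolated)
Conditions: n-BuLi, TMEDA, THF, 0 °C; then CuBr·SMe2 (10 mol %), 9, −78 °C → rt
Reagents that add atoms: none
Why: Directed ortho-lithiation beside a methoxy group, then copper-assisted SN2 allylation at the primary allylic bromide, which should keep the 2E geometry.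

**Step 6**
Reactants: 11 2-geranyl-1,4-dimethoxybenzene
Product: 12 (2E,6E)-8-(2,5-dimethoxyphenyl)-2,6-dimethylocta-2,6-dien-1-ol
Conditions: SeO2 (cat.), t-BuOOH, salicylic acid (cat.), CH2Cl2, 0 °C → rt
Reagents that add atoms: tert-butyl hydroperoxide, CC(C)(C)OO (one oxygen atom, passed on through the SeO2 catalyst)
Why: Riley-type allylic oxidation (ene reaction, then [2,3]-sigmatropic shift) goes to the E-methyl group of the more electron-rich, more accessible terminal trisubstituted alkene, which sets the second E-alkene.

**Step 7**
Reactants: 12 (2E,6E)-8-(2,5-dimethoxyphenyl)-2,6-dimethylocta-2,6-dien-1-ol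
Product: 13 2-[(2E,6E)-8-bromo-3,7-dimethylocta-2,6-dien-1-yl]-1,4-dimethoxybenzene
Conditions: CBr4, PPh3, CH2Cl2, 0 °C
Reagents that add atoms: carbon tetrabromide, BrC(Br)(Br)Br
Why: Appel reaction; SN2 displacement of the oxyphosphonium group at the primary allylic carbon under neutral conditions should avoid allylic transposition and E/Z scrambling.

**Step 8**
Reactants: 7 β-cyclogeranyl phenyl sulfone; 13 2-[(2E,6E)-8-bromo-3,7-dimethylocta-2,6-dien-1-yl]-1,4-dimethoxybenzene
Product: 15 2-[(2E,6E)-3,7-dimethyl-9-(phenylsulfonyl)-9-(2,6,6-trimethylcyclohex-1-en-1-yl)nona-2,6-dien-1-yl]-1,4-dimethoxybenzene (racemic), via lithiated sulfone 14 (not isolated)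
Conditions: n-BuLi, THF, −78 °C; then 13, −78 → −20 °C
Reagents that add atoms: none
Why: Julia-type alkylation: the sulfonyl-stabilised allyl anion reacts at its α-carbon with the primary allylic bromide by SN2, joining the ring and chain fragments. The new stereocentre is not controlled and is removed in step 9.

**Step 9**
Reactants: 15 the alkylated sulfone
Product: 16 2-[(2E,6E)-3,7-dimethyl-9-(2,6,6-trimethylcyclohex-1-en-1-yl)nona-2,6-dien-1-yl]-1,4-dimethoxybenzene
Conditions: PdCl2(dppp) (5 mol %), LiBHEt3, THF, 0 °C → rt
Reagents that add atoms: none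
Why: Palladium-catalysed hydride desulfonylation of an allylic sulfone: zerovalent palladium ionises the allylic C–S bond, and hydride should go to the less substituted π-allyl terminus (the former sulfone carbon), which keeps the tetrasubstituted ring alkene in place.

**Step 10**
Reactants: 16 the dimethyl ether of the target
Product: 18 jaspaquinol, via jaspaquinone 17 (not isolated)
Conditions: (NH4)2Ce(NO3)6, MeCN–H2O, 0 °C; then aq. Na2S2O4, Et2O, rt
Reagents that add atoms: water, O (both ring oxygens of 17 and 18; the ether oxygens leave with methanol)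
Why: Oxidative demethylation of a 1,4-dimethoxyarene by tetravalent cerium (electron transfer, ipso attack of water, loss of methanol) gives the quinone, which dithionite reduces to the hydroquinone. The isolated alkenes are harder to oxidise than the arene and should survive a short, cold exposure.

**Compound list**
1 | but-2-ynal | CC#CC=O | starting material
2 | 4-methylpenta-1,3-diene | CC(C)=CC=C | starting material
3 | 2,6,6-trimethylcyclohexa-1,4-diene-1-carbaldehyde | CC1=C(C=O)C(C)(C)C=CC1 | intermediate
4 | (2,6,6-trimethylcyclohexa-1,4-dien-1-yl)methanol | CC1=C(CO)C(C)(C)C=CC1 | intermediate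
5 | β-cyclogeraniol, (2,6,6-trimethylcyclohex-1-en-1-yl)methanol | CC1=C(CO)C(C)(C)CCC1 | intermediate
6 | β-cyclogeranyl bromide, 2-(bromomethyl)-1,3,3-trimethylcyclohex-1-ene | CC1=C(CBr)C(C)(C)CCC1 | intermediate
7 | β-cyclogeranyl phenyl sulfone | CC1=C(CS(=O)(=O)c2ccccc2)C(C)(C)CCC1 | intermediate
8 | 1,4-dimethoxybenzene | COc1ccc(OC)cc1 | starting material
9 | geranyl bromide, (2E)-1-bromo-3,7-dimethylocta-2,6-diene | CC(C)=CCC/C(C)=C/CBr | starting material
10 | 2,5-dimethoxyphenyllithium | [Li]c1cc(OC)ccc1OC | intermediate
11 | 2-geranyl-1,4-dimethoxybenzene | COc1ccc(OC)c(C/C=C(\C)CCC=C(C)C)c1 | intermediate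
12 | (2E,6E)-8-(2,5-dimethoxyphenyl)-2,6-dimethylocta-2,6-dien-1-ol | COc1ccc(OC)c(C/C=C(\C)CC/C=C(\C)CO)c1 | intermediate
13 | 2-[(2E,6E)-8-bromo-3,7-dimethylocta-2,6-dien-1-yl]-1,4-dimethoxybenzene | COc1ccc(OC)c(C/C=C(\C)CC/C=C(\C)CBr)c1 | intermediate
14 | α-lithio derivative of β-cyclogeranyl phenyl sulfone | CC1=C(C([Li])S(=O)(=O)c2ccccc2)C(C)(C)CCC1 | intermediate
15 | 2-[(2E,6E)-3,7-dimethyl-9-(phenylsulfonyl)-9-(2,6,6-trimethylcyclohex-1-en-1-yl)nona-2,6-dien-1-yl]-1,4-dimethoxybenzene, racemic | CC1=C(C(C/C(C)=C/CC/C(C)=C/Cc2cc(OC)ccc2OC)S(=O)(=O)c2ccccc2)C(C)(C)CCC1 | intermediate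
16 | 2-[(2E,6E)-3,7-dimethyl-9-(2,6,6-trimethylcyclohex-1-en-1-yl)nona-2,6-dien-1-yl]-1,4-dimethoxybenzene | CC1=C(CC/C(C)=C/CC/C(C)=C/Cc2cc(OC)ccc2OC)C(C)(C)CCC1 | intermediate
17 | jaspaquinone, 2-[(2E,6E)-3,7-dimethyl-9-(2,6,6-trimethylcyclohex-1-en-1-yl)nona-2,6-dien-1-yl]cyclohexa-2,5-diene-1,4-dione | CC1=C(CC/C(C)=C/CC/C(C)=C/CC2=CC(=O)C=CC2=O)C(C)(C)CCC1 | intermediate
18 | jaspaquinol, 2-[(2E,6E)-3,7-dimethyl-9-(2,6,6-trimethylcyclohex-1-en-1-yl)nona-2,6-dien-1-yl]benzene-1,4-diol | CC1=C(CC/C(C)=C/CC/C(C)=C/Cc2cc(O)ccc2O)C(C)(C)CCC1 | target

**Totals**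
Total step count: 10.
Longest linear sequence: 7 steps (steps 1–4, then 8–10); the other branch is 6 steps (5–7, then 8–10).

**Steps most likely to fail, with fallbacks**

Step 1. The inward methyl group of 2 disfavours the s-cis conformer, so the cycloaddition may be slow, and at the temperature needed oligomerisation of the diene or the ynal may take over. The fallback replaces the cycloaddition by a cation–olefin ring closure. It sets out from geranyl bromide 9: displacement with PhSO2Na in DMF should give geranyl phenyl sulfone F1. Concentrated H2SO4 in AcOH (0–20 °C) should protonate the terminal alkene and close the ring by attack of the internal alkene. This is expected to give first the α-cyclogeranyl phenyl sulfone F2 (trisubstituted ring alkene, racemic) beside 7, and continued exposure to the acid is expected to move the double bond to the tetrasubstituted position. The route is rejoined at 7; steps 1–4 are then not needed.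

Step 6. The allylic oxidation may attack the doubly activated aryl–CH2–CH= position or the internal alkene as well, and may run on to the enal. The fallback replaces C–H oxidation by olefin cross-metathesis. It sets out from 11: methacrolein (excess) with the second-generation Hoveyda–Grubbs catalyst RuCl2(H2IMes)(=CH-C6H4-2-OiPr) in CH2Cl2 at 40 °C should exchange the isopropylidene terminus for an (E)-2-methylpropenal terminus and give the enal (2E,6E)-8-(2,5-dimethoxyphenyl)-2,6-dimethylocta-2,6-dienal F3. Luche reduction (NaBH4, CeCl3·7H2O, MeOH, 0 °C) then returns to the route at 12.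

Step 9. Ionisation of the hindered allylic sulfone may be slow, and hydride may be delivered to the ring carbon instead, which would move the double bond out of the ring. The fallback joins the fragments without a removable auxiliary. It sets out from alcohol 12 and the crude bromide 6 from step 4. MsCl, LiCl and 2,4,6-collidine in DMF at 0 °C should give the allylic chloride 2-[(2E,6E)-8-chloro-3,7-dimethylocta-2,6-dien-1-yl]-1,4-dimethoxybenzene F4. Activated barium (from BaI2 and lithium biphenylide, THF, −78 °C) should convert F4 into the allylbarium chloride F5. Addition of 6 at −78 °C is expected to give the α,α′-coupled 1,5-diene with retention of alkene geometry, which is 16 directly. The route is rejoined at 16; steps 7–9 and the sulfinate half of step 4 are then not needed.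

**Further compounds**
F1 | step 1 | geranyl phenyl sulfone | CC(C)=CCC/C(C)=C/CS(=O)(=O)c1ccccc1
F2 | step 1 | α-cyclogeranyl phenyl sulfone, racemic | CC1=CCCC(C)(C)C1CS(=O)(=O)c1ccccc1
F3 | step 6 | (2E,6E)-8-(2,5-dimethoxyphenyl)-2,6-dimethylocta-2,6-dienal | COc1ccc(OC)c(C/C=C(\C)CC/C=C(\C)C=O)c1
F4 | step 9 | 2-[(2E,6E)-8-chloro-3,7-dimethylocta-2,6-dien-1-yl]-1,4-dimethoxybenzene | COc1ccc(OC)c(C/C=C(\C)CC/C=C(\C)CCl)c1
F5 | step 9 | [(2E,6E)-8-(2,5-dimethoxyphenyl)-2,6-dimethylocta-2,6-dien-1-yl]barium chloride | COc1ccc(OC)c(C/C=C(\C)CC/C=C(\C)C[Ba]Cl)c1
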